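**Retrosynthetic overview**

- The target is an open-chain anti-(3S,5S)-1,3-diol between guaiacyl ring A (on C1) and syringyl ring B (on C7). No ring is formed in the route: both benzene rings are bought and carried as TIPS ethers.
- Key disconnection C3–C4. C3 enters as the α-lithiated carbamate carbon of the ring A half. C4 enters as the primary C–B carbon of a 1,2-bis(boronic ester), whose secondary C–B bond is the future C5–OH. One flask (lithiation–borylation–oxidation) joins two donor carbons, sets C3 and unveils both hydroxyls.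
- Enabling feature: the triad C3(OH)–C4H2–C5(OH). C4 is an unsubstituted methylene between two oxygen-bearing carbons, so C4/C5 map onto a terminal alkene (asymmetric diboration). The C3 oxygen, as a carbamate, first acidifies C3–H and then leaves.
- Ring A half: eugenol (silylation, hydroboration–oxidation, carbamoylation). Ring B half: 4-bromo-2,6-dimethoxyphenol (silylation, Negishi butenylation, platinum-catalysed diboration). Last step: desilylation.

Key step: step 7

Assumption: the antipode of the TADDOL phosphonite ligand in step 6 is the one that delivers the (R)-configured bis(boronic ester); the sense is taken from simple 1-alkenes, and the other antipode is used if a first run shows the opposite sense.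

Abbreviations: TIPS = triisopropylsilyl; Cb = N,N-diisopropylcarbamoyl; pin = pinacolato.

**Step 1**
Reactants: 1 eugenol (4-allyl-2-methoxyphenol)
Product: 2 triisopropyl[2-methoxy-4-(prop-2-en-1-yl)phenoxy]silane
Conditions: TIPSCl, imidazole, DMF, rt
Reagents that add atoms: triisopropylsilyl chloride, CC(C)[Si](Cl)(C(C)C)C(C)C
Why: Imidazole-mediated O-silylation (nucleophilic substitution at silicon) of the only acidic OH should give the aryl TIPS ether, chosen because it is bulky enough to resist s-BuLi and cold basic peroxide and is removed by fluoride at the end.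

**Step 2**
Reactants: 2 triisopropyl[2-methoxy-4-(prop-2-en-1-yl)phenoxy]silane
Product: 4 3-[3-methoxy-4-(triisopropylsilyloxy)phenyl]propan-1-ol, via B-alkyl-9-BBN adduct 3 (not isolated)
Conditions: 9-BBN, THF, 0 °C to rt; then 3 M NaOH, 30% H2O2, 0 °C
Reagents that add atoms: hydrogen peroxide, OO; 9-borabicyclo[3.3.1]nonane, B1C2CCCC1CCC2 (boron and ring carbons of intermediate 3 only)
Why: Anti-Markovnikov hydroboration of the terminal alkene with the bulky 9-BBN and oxidation of the C–B bond with retention (hydroboration–oxidation) should give the primary alcohol, the hindered aryl TIPS ether tolerating cold basic peroxide for the short reaction time.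

**Step 3**
Reactants: 4 3-[3-methoxy-4-(triisopropylsilyloxy)phenyl]propan-1-ol
Product: 5 3-[3-methoxy-4-(triisopropylsilyloxy)phenyl]propyl N,N-diisopropylcarbamate
Conditions: CbCl, Et3N, CH2Cl2, reflux
Reagents that add atoms: N,N-diisopropylcarbamoyl chloride, CC(C)N(C(C)C)C(Cl)=O
Why: Nucleophilic acyl substitution at the carbamoyl chloride by the primary alcohol installs the carbamate that later directs and stabilises lithiation at C3 and then serves as the leaving group.

**Step 4**
Reactants: 6 4-bromo-2,6-dimethoxyphenol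
Product: 7 (4-bromo-2,6-dimethoxyphenoxy)triisopropylsilane
Conditions: TIPSCl, imidazole, DMF, 40 °C
Reagents that add atoms: triisopropylsilyl chloride, CC(C)[Si](Cl)(C(C)C)C(C)C
Why: The same O-silylation as in step 1 should protect the phenol flanked by two methoxy groups, gentle warming compensating for the hindrance.

**Step 5**
Reactants: 7 (4-bromo-2,6-dimethoxyphenoxy)triisopropylsilane; 8 but-3-en-1-ylzinc bromide (CH2=CHCH2CH2ZnBr, solution in THF)
Product: 9 [4-(but-3-en-1-yl)-2,6-dimethoxyphenoxy]triisopropylsilane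
Conditions: Pd(OAc)2 (2 mol%), SPhos (4 mol%), THF, rt to 50 °C
Reagents that add atoms: none
Why: Negishi coupling (oxidative addition of the aryl bromide to zerovalent palladium, transmetalation from the primary alkylzinc, reductive elimination made faster than β-hydride elimination by the bulky biarylphosphine) should give the butenyl arene with the terminal alkene in place.

**Step 6**
Reactants: 9 [4-(but-3-en-1-yl)-2,6-dimethoxyphenoxy]triisopropylsilane
Product: 10 (R)-2,2'-{4-[3,5-dimethoxy-4-(triisopropylsilyloxy)phenyl]butane-1,2-diyl}bis(4,4,5,5-tetramethyl-1,3,2-dioxaborolane)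
Conditions: Pt(dba)3 (1 mol%), 3,5-diisopropylphenyl-TADDOL phenylphosphonite (1.2 mol%, antipode as in the assumption), B2pin2 (1.05 equiv), THF, 60 °C
Reagents that add atoms: bis(pinacolato)diboron, CC1(C)OB(OC1(C)C)B1OC(C)(C)C(C)(C)O1
Why: Platinum-catalysed enantioselective alkene diboration (oxidative addition of B–B to zerovalent platinum, face-selective insertion of the terminal alkene, C–B reductive elimination) adds both boryl groups syn, and the chiral phosphonite on platinum sets the C5 stereocenter (descriptor R because boron ranks below carbon; it becomes 5S on oxidation).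

**Step 7**
Reactants: 5 3-[3-methoxy-4-(triisopropylsilyloxy)phenyl]propyl N,N-diisopropylcarbamate; 10 (R)-2,2'-{4-[3,5-dimethoxy-4-(triisopropylsilyloxy)phenyl]butane-1,2-diyl}bis(4,4,5,5-tetramethyl-1,3,2-dioxaborolane)
Product: 14 (3S,5S)-7-[3,5-dimethoxy-4-(triisopropylsilyloxy)phenyl]-1-[3-methoxy-4-(triisopropylsilyloxy)phenyl]heptane-3,5-diol, via lithiated carbamate 11 (not isolated), via lithium boronate complex 12 (not isolated), via 1,3-bis(boronic ester) 13 (not isolated)
Conditions: 5 (1.2 equiv), s-BuLi (1.15 equiv), (+)-sparteine (1.2 equiv), Et2O, −78 °C, 5 h; 10 (1.0 equiv) in Et2O, −78 °C, 1 h; reflux, 16 h; then THF, 2 M NaOH, 30% H2O2, 0 °C to rt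
Reagents that add atoms: hydrogen peroxide, OO (the two hydroxyl oxygens of 14); sec-butyllithium, CCC(C)[Li] (lithium of intermediates 11 and 12 only)
Why: s-BuLi bound to (+)-sparteine removes one of the two enantiotopic C3–H atoms next to the carbamate oxygen of 5 to give the configurationally stable carbanion 11, which adds with retention to the primary boron of 10 to give boronate 12; on warming, the C4 methylene migrates from boron to C3 anti to the leaving carbamate (1,2-metallate shift, inversion at C3) to give 13, whose two C–B bonds are then oxidised with retention. The closest known reaction type is the lithiation–borylation homologation (Hoppe lithiation followed by a Matteson-type 1,2-shift) of a 1,2-bis(boronic ester) from alkene diboration at its primary boron, followed by oxidation to a 1,3-diol. No ring is closed. The new C3 stereocenter is under reagent control by the chiral diamine ((+)-sparteine gives the (R)-lithio species, and retention, inversion and retention lead to 3S), C5 is carried over from 10, so the anti relationship follows from the pairing of the two chiral reagents and not from the substrate. The step needs site selectivity between the two boronic esters, secured by the smaller steric demand of the CH2–B group compared with the CH–B group, and deprotonation at C3 and not on ring A, secured by precomplexation of the base to the carbamate carbonyl and by the bulky TIPS ether. Both carbons joined are donors (a carbanion and a boron-bound alkyl group), and the carbamate oxygen reverses the polarity of C3 inside the boronate, which is what allows this union.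

**Step 8**
Reactants: 14 (3S,5S)-7-[3,5-dimethoxy-4-(triisopropylsilyloxy)phenyl]-1-[3-methoxy-4-(triisopropylsilyloxy)phenyl]heptane-3,5-diol
Product: 15 (3S,5S)-1-(4-hydroxy-3-methoxyphenyl)-7-(4-hydroxy-3,5-dimethoxyphenyl)heptane-3,5-diol
Conditions: Bu4NF (2.4 equiv), AcOH (2.4 equiv), THF, 0 °C to rt
Reagents that add atoms: none
Why: Fluoride attacks silicon and cleaves both aryl Si–O bonds (desilylation) while acetic acid protonates the phenoxides as they form, so the oxidation-prone electron-rich phenols and the two secondary carbinol centers are left untouched.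

**Compound list**

1 | eugenol (4-allyl-2-methoxyphenol) | COc1cc(CC=C)ccc1O | starting material
2 | triisopropyl[2-methoxy-4-(prop-2-en-1-yl)phenoxy]silane | COc1cc(CC=C)ccc1O[Si](C(C)C)(C(C)C)C(C)C | intermediate
3 | 9-{3-[3-methoxy-4-(triisopropylsilyloxy)phenyl]propyl}-9-borabicyclo[3.3.1]nonane (not isolated) | COc1cc(CCCB2C3CCCC2CCC3)ccc1O[Si](C(C)C)(C(C)C)C(C)C | intermediate
4 | 3-[3-methoxy-4-(triisopropylsilyloxy)phenyl]propan-1-ol | COc1cc(CCCO)ccc1O[Si](C(C)C)(C(C)C)C(C)C | intermediate
5 | 3-[3-methoxy-4-(triisopropylsilyloxy)phenyl]propyl N,N-diisopropylcarbamate | COc1cc(CCCOC(=O)N(C(C)C)C(C)C)ccc1O[Si](C(C)C)(C(C)C)C(C)C | intermediate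
6 | 4-bromo-2,6-dimethoxyphenol | COc1cc(Br)cc(OC)c1O | starting material
7 | (4-bromo-2,6-dimethoxyphenoxy)triisopropylsilane | COc1cc(Br)cc(OC)c1O[Si](C(C)C)(C(C)C)C(C)C | intermediate
8 | but-3-en-1-ylzinc bromide | C=CCC[Zn]Br | starting material
9 | [4-(but-3-en-1-yl)-2,6-dimethoxyphenoxy]triisopropylsilane | COc1cc(CCC=C)cc(OC)c1O[Si](C(C)C)(C(C)C)C(C)C | intermediate
10 | (R)-2,2'-{4-[3,5-dimethoxy-4-(triisopropylsilyloxy)phenyl]butane-1,2-diyl}bis(4,4,5,5-tetramethyl-1,3,2-dioxaborolane) | CC1(C)OB(OC1(C)C)C[C@@H](B2OC(C)(C)C(C)(C)O2)CCc3cc(OC)c(O[Si](C(C)C)(C(C)C)C(C)C)c(OC)c3 | intermediate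
11 | (1R)-1-lithio-3-[3-methoxy-4-(triisopropylsilyloxy)phenyl]propyl N,N-diisopropylcarbamate, formed as its (+)-sparteine complex and drawn without the diamine (not isolated) | COc1cc(CC[C@H](OC(=O)N(C(C)C)C(C)C)[Li])ccc1O[Si](C(C)C)(C(C)C)C(C)C | intermediate
12 | lithium boronate complex: the primary boron of 10 bound in addition to the (R)-configured carbamate-bearing carbon of 11 (not isolated) | COc1cc(CC[C@H](OC(=O)N(C(C)C)C(C)C)[B-]3(OC(C)(C)C(C)(C)O3)C[C@@H](B4OC(C)(C)C(C)(C)O4)CCc2cc(OC)c(O[Si](C(C)C)(C(C)C)C(C)C)c(OC)c2)ccc1O[Si](C(C)C)(C(C)C)C(C)C.[Li+] | intermediate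
13 | 2,2'-{(3S,5S)-7-[3,5-dimethoxy-4-(triisopropylsilyloxy)phenyl]-1-[3-methoxy-4-(triisopropylsilyloxy)phenyl]heptane-3,5-diyl}bis(4,4,5,5-tetramethyl-1,3,2-dioxaborolane) (not isolated) | COc1cc(CC[C@H](B3OC(C)(C)C(C)(C)O3)C[C@@H](B4OC(C)(C)C(C)(C)O4)CCc2cc(OC)c(O[Si](C(C)C)(C(C)C)C(C)C)c(OC)c2)ccc1O[Si](C(C)C)(C(C)C)C(C)C | intermediate
14 | (3S,5S)-7-[3,5-dimethoxy-4-(triisopropylsilyloxy)phenyl]-1-[3-methoxy-4-(triisopropylsilyloxy)phenyl]heptane-3,5-diol | COc1cc(CC[C@H](O)C[C@@H](O)CCc2cc(OC)c(O[Si](C(C)C)(C(C)C)C(C)C)c(OC)c2)ccc1O[Si](C(C)C)(C(C)C)C(C)C | intermediate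
15 | (3S,5S)-1-(4-hydroxy-3-methoxyphenyl)-7-(4-hydroxy-3,5-dimethoxyphenyl)heptane-3,5-diol | COc1cc(CC[C@H](O)C[C@@H](O)CCc2cc(OC)c(O)c(OC)c2)ccc1O | target

**Step count**

Total: 8 steps. Longest linear sequence: 5 steps (1, 2, 3, 7, 8; the branch 4, 5, 6, 7, 8 is equally long).

**Steps most likely to fail**

1. Step 7. What may go wrong: loss of site selectivity between the primary and the secondary boronic ester, stalling at the boronate stage (incomplete 1,2-shift or reversion to the components), or competing lithiation of ring A. Fallback: the same C3–C4 bond is made by a Corey–Seebach dithiane–epoxide union; it sets out from 4 and 10 and comes back at 14.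
   - Alcohol 4 is oxidised (Dess–Martin periodinane, CH2Cl2) to 3-[3-methoxy-4-(triisopropylsilyloxy)phenyl]propanal F1, which with propane-1,3-dithiol and BF3·OEt2 (CH2Cl2, 0 °C) should give 2-{2-[3-methoxy-4-(triisopropylsilyloxy)phenyl]ethyl}-1,3-dithiane F2.
   - Bis(boronic ester) 10 is oxidised (NaOH, H2O2, THF, 0 °C) with retention to (2S)-4-[3,5-dimethoxy-4-(triisopropylsilyloxy)phenyl]butane-1,2-diol F3.
   - F3 is tosylated at the primary hydroxyl (TsCl, Bu2SnO cat., Et3N, CH2Cl2) to (2S)-4-[3,5-dimethoxy-4-(triisopropylsilyloxy)phenyl]-2-hydroxybutyl 4-methylbenzenesulfonate F4, and closed (NaH, THF, 0 °C) to (2S)-2-{2-[3,5-dimethoxy-4-(triisopropylsilyloxy)phenyl]ethyl}oxirane F5.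
   - The 2-lithio derivative of F2 (t-BuLi, THF/HMPA, −78 °C) opens F5 at its terminal carbon to give (2S)-4-[3,5-dimethoxy-4-(triisopropylsilyloxy)phenyl]-1-(2-{2-[3-methoxy-4-(triisopropylsilyloxy)phenyl]ethyl}-1,3-dithian-2-yl)butan-2-ol F6.
   - Dithiane removal (MeI, CaCO3, MeCN/H2O, 45 °C) gives (5S)-7-[3,5-dimethoxy-4-(triisopropylsilyloxy)phenyl]-5-hydroxy-1-[3-methoxy-4-(triisopropylsilyloxy)phenyl]heptan-3-one F7.
   - Evans–Saksena reduction (Me4NBH(OAc)3, MeCN/AcOH, −30 °C; intramolecular hydride delivery from the C5 alkoxyborohydride) should set C3 anti to C5 and deliver 14.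

2. Step 6. What may go wrong: insufficient facial selectivity in the diboration, which erodes the configuration at C5 and later appears as the syn-diol series. Fallback: the second boron is introduced by enantioselective copper–boron addition instead; it sets out from 9 and comes back at 10.
   - Cross-metathesis of 9 with vinylboronic acid pinacol ester (second-generation Grubbs catalyst, RuCl2(=CHPh)(PCy3)(H2IMes), CH2Cl2, 40 °C) should give 2-{(1E)-4-[3,5-dimethoxy-4-(triisopropylsilyloxy)phenyl]but-1-en-1-yl}-4,4,5,5-tetramethyl-1,3,2-dioxaborolane F8.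
   - Enantioselective protoboration of F8 (CuCl, chiral imidazolinium salt as carbene precursor, NaOt-Bu, B2pin2, MeOH, THF, −15 °C) places the new boron on the carbon remote from the existing one, with the antipode of the carbene ligand chosen for the (R)-product, and gives 10.

3. Step 5. What may go wrong: slow oxidative addition into the electron-rich aryl bromide, protodezincation of the reagent, or migration of the terminal double bond along the chain. Fallback: the butenyl chain is built by Heck arylation and olefination; it sets out from 7 and comes back at 9.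
   - Heck reaction of 7 with allyl alcohol under Jeffery conditions (Pd(OAc)2, Bu4NCl, NaHCO3, DMF, 60–80 °C; β-hydride elimination toward the carbinol carbon and tautomerisation) should give 3-[3,5-dimethoxy-4-(triisopropylsilyloxy)phenyl]propanal F9.
   - Wittig methylenation of F9 (Ph3PCH3Br, KOt-Bu, THF, 0 °C) gives 9.

**Further compounds**

F1 | step 7 | 3-[3-methoxy-4-(triisopropylsilyloxy)phenyl]propanal | COc1cc(CCC=O)ccc1O[Si](C(C)C)(C(C)C)C(C)C
F2 | step 7 | 2-{2-[3-methoxy-4-(triisopropylsilyloxy)phenyl]ethyl}-1,3-dithiane | COc1cc(CCC2SCCCS2)ccc1O[Si](C(C)C)(C(C)C)C(C)C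
F3 | step 7 | (2S)-4-[3,5-dimethoxy-4-(triisopropylsilyloxy)phenyl]butane-1,2-diol | OC[C@@H](O)CCc1cc(OC)c(O[Si](C(C)C)(C(C)C)C(C)C)c(OC)c1
F4 | step 7 | (2S)-4-[3,5-dimethoxy-4-(triisopropylsilyloxy)phenyl]-2-hydroxybutyl 4-methylbenzenesulfonate | Cc1ccc(cc1)S(=O)(=O)OC[C@@H](O)CCc2cc(OC)c(O[Si](C(C)C)(C(C)C)C(C)C)c(OC)c2
F5 | step 7 | (2S)-2-{2-[3,5-dimethoxy-4-(triisopropylsilyloxy)phenyl]ethyl}oxirane | COc1cc(CC[C@H]2CO2)cc(OC)c1O[Si](C(C)C)(C(C)C)C(C)C
F6 | step 7 | (2S)-4-[3,5-dimethoxy-4-(triisopropylsilyloxy)phenyl]-1-(2-{2-[3-methoxy-4-(triisopropylsilyloxy)phenyl]ethyl}-1,3-dithian-2-yl)butan-2-ol | COc1cc(CCC3(SCCCS3)C[C@@H](O)CCc2cc(OC)c(O[Si](C(C)C)(C(C)C)C(C)C)c(OC)c2)ccc1O[Si](C(C)C)(C(C)C)C(C)C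
F7 | step 7 | (5S)-7-[3,5-dimethoxy-4-(triisopropylsilyloxy)phenyl]-5-hydroxy-1-[3-methoxy-4-(triisopropylsilyloxy)phenyl]heptan-3-one | COc1cc(CCC(=O)C[C@@H](O)CCc2cc(OC)c(O[Si](C(C)C)(C(C)C)C(C)C)c(OC)c2)ccc1O[Si](C(C)C)(C(C)C)C(C)C
F8 | step 6 | 2-{(1E)-4-[3,5-dimethoxy-4-(triisopropylsilyloxy)phenyl]but-1-en-1-yl}-4,4,5,5-tetramethyl-1,3,2-dioxaborolane | COc1cc(CC/C=C/B2OC(C)(C)C(C)(C)O2)cc(OC)c1O[Si](C(C)C)(C(C)C)C(C)C
F9 | step 5 | 3-[3,5-dimethoxy-4-(triisopropylsilyloxy)phenyl]propanal | COc1cc(CCC=O)cc(OC)c1O[Si](C(C)C)(C(C)C)C(C)C
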